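**Retrosynthetic overview**
15 ⇐ 14: the two free phenols (6-OH on ring A, 2'-OH on ring B) are carried as MOM acetals and released together in the last step.
14 ⇐ 6 + 10 + CO: all three bonds of C2 (C2–C1', C2–C3, C2–O1) are cut at once. A Pd-catalysed carbonylative three-component annulation makes C2–C1' by CO insertion into the C1'–Pd bond and then closes ring C. Ring C is the only ring that is built; rings A and B are bought as arenes.
Enabling feature: C2 of ring C bears no hydrogen, stands at the carboxyl oxidation level and has only three neighbours (C1' of ring B, C3, O1). O1–H and the C3 methyl group sit 1,5 to each other in a ring-A 2-hydroxyacetophenone, so C2 can be delivered as CO in a [5+1] closure. C1' lies between the oxygen-bearing C2' and C6', the site that directed lithiation hits.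
6 ⇐ 1,2,3,5-tetramethoxybenzene: acylation with ortho-ether cleavage, Elbs para-hydroxylation (C8a–O1 and C6–OH are para on ring A), then MOM protection of the non-chelated OH.
10 ⇐ 3-methoxyphenol: MOM protection, then lithiation–iodination between the two oxygen substituents.

Key step: step 6

Remark on the chemistry: the target SMILES holds no stereocentre. The C2–C1' axis is flanked on the ring-C side only by O1 and C3–H and is assumed to rotate freely. The compound is therefore treated as achiral and no step has to control configuration.

**Route**

Step 1
Reactants: 1 1,2,3,5-tetramethoxybenzene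
Product: 3 2-hydroxy-3,4,6-trimethoxyacetophenone, via 2,3,4,6-tetramethoxyacetophenone 2 (not isolated)
Conditions: AcCl (1.2 equiv), AlCl3 (2.5 equiv), Et2O, 0 °C to rt; aq HCl work-up
Reagents that add atoms: acetyl chloride, CC(=O)Cl
Why: Friedel–Crafts acylation at one of the two equivalent free positions of 1 gives 2, and the aluminium chelate between the acetyl oxygen and an ortho ether oxygen should then cleave the C2 methyl ether, which is buttressed between the acetyl group and the C3 methoxy group and twisted out of the ring plane, rather than the less crowded C6 methyl ether.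

Step 2
Reactants: 3 2-hydroxy-3,4,6-trimethoxyacetophenone
Product: 5 2,5-dihydroxy-3,4,6-trimethoxyacetophenone, via potassium aryl sulfate 4 (not isolated)
Conditions: K2S2O8 (1.1 equiv), aq KOH, N2, 0 °C to rt; then aq HCl, 85 °C
Reagents that add atoms: potassium peroxodisulfate, [K+].[K+].[O-]S(=O)(=O)OOS(=O)(=O)[O-]
Why: In the Elbs persulfate oxidation the phenolate attacks the peroxide oxygen through its para carbon, here the only unsubstituted ring position, and acid hydrolysis of aryl sulfate 4 should free the hydroquinone.

Step 3
Reactants: 5 2,5-dihydroxy-3,4,6-trimethoxyacetophenone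
Product: 6 1-[2-hydroxy-3,4,6-trimethoxy-5-(methoxymethoxy)phenyl]ethanone
Conditions: MOMCl (1.05 equiv), K2CO3 (1.5 equiv), acetone, N2, 0 °C to rt
Reagents that add atoms: chloromethyl methyl ether, COCCl
Why: In this Williamson-type O-alkylation the 2-OH is locked in a hydrogen bond to the acetyl oxygen and is a poor nucleophile, so one equivalent of the chloro ether should go to the 5-OH.

Step 4
Reactants: 7 3-methoxyphenol
Product: 8 1-methoxy-3-(methoxymethoxy)benzene
Conditions: MOMCl (1.2 equiv), K2CO3 (2 equiv), acetone, rt
Reagents that add atoms: chloromethyl methyl ether, COCCl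
Why: Williamson-type O-alkylation of the phenolate with the reactive α-chloro ether gives the MOM acetal, which serves next as a directing group and later as the mask of 2'-O.

Step 5
Reactants: 8 1-methoxy-3-(methoxymethoxy)benzene
Product: 10 2-iodo-1-methoxy-3-(methoxymethoxy)benzene, via aryllithium 9 (not isolated)
Conditions: n-BuLi (1.1 equiv), THF, 0 °C; I2 (1.2 equiv), −78 °C to rt
Reagents that add atoms: iodine, II
Why: In this directed ortho-metalation the OMe and OMOM groups cooperate to place lithium on their common ortho carbon, and iodinolysis of 9 fixes the halogen at the future C1'.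

Step 6
Reactants: 6 1-[2-hydroxy-3,4,6-trimethoxy-5-(methoxymethoxy)phenyl]ethanone; 10 2-iodo-1-methoxy-3-(methoxymethoxy)benzene; 11 carbon monoxide
Product: 14 5,7,8-trimethoxy-6-(methoxymethoxy)-2-[2-methoxy-6-(methoxymethoxy)phenyl]-4H-chromen-4-one, via aryl ester 12 (not isolated), via 1,3-diketone 13 (not isolated)
Conditions: Pd(OAc)2 (5 mol %), dppb (10 mol %), DBU (3 equiv), CO (10 bar), DMSO, 120 °C
Reagents that add atoms: none
Why: Oxidative addition of Pd(0) into the C1'–I bond of 10 and migratory insertion of CO 11 forge the C2–C1' bond as an aroyl–palladium species, which acylates the only free hydroxyl of 6 (O1–H, acyl transfer assisted by DBU) to give ester 12. DBU then enolises the acetyl group and a Baker–Venkataraman O-to-C acyl shift makes C2–C3 (diketone 13), after which O1 adds to the C2 carbonyl in a 6-exo-trig closure and loss of water from the hemiketal turns ring C into the 4-pyranone of 14. The closest known reaction type is the palladium-catalysed carbonylative annulation of aryl halides with 2-hydroxyacetophenones to flavones, together with the DBU-mediated one-pot ester-to-flavone sequence. No stereocentre is formed. The step needs carbonylative rather than direct coupling, which CO pressure and the steric relief that insertion brings to the doubly ortho-substituted aryl–palladium should secure, and it needs a single direction of cyclisation, which is secured because 6-O and 2'-O are MOM-masked and O1–H is the only oxygen nucleophile. The position of the new bond on ring B is fixed by the iodine placed at C1' in step 5.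

Step 7
Reactants: 14 5,7,8-trimethoxy-6-(methoxymethoxy)-2-[2-methoxy-6-(methoxymethoxy)phenyl]-4H-chromen-4-one
Product: 15 6-hydroxy-2-(2-hydroxy-6-methoxyphenyl)-5,7,8-trimethoxy-4H-chromen-4-one (6,2'-dihydroxy-5,7,8,6'-tetramethoxyflavone)
Conditions: conc. HCl (cat.), MeOH, 50 °C
Reagents that add atoms: none
Why: Acid-catalysed transacetalisation to methanol should cleave both aryl MOM acetals, while the four aryl methyl ethers and the pyranone are inert to dilute acid.

**Compound list**
1 | 1,2,3,5-tetramethoxybenzene | COc1cc(OC)c(OC)c(OC)c1 | starting material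
2 | 2,3,4,6-tetramethoxyacetophenone | CC(=O)c1c(OC)cc(OC)c(OC)c1OC | intermediate
3 | 2-hydroxy-3,4,6-trimethoxyacetophenone | CC(=O)c1c(OC)cc(OC)c(OC)c1O | intermediate
4 | potassium 3-acetyl-4-hydroxy-2,5,6-trimethoxyphenyl sulfate | CC(=O)c1c(OC)c(OS(=O)(=O)[O-])c(OC)c(OC)c1O.[K+] | intermediate
5 | 2,5-dihydroxy-3,4,6-trimethoxyacetophenone | CC(=O)c1c(OC)c(O)c(OC)c(OC)c1O | intermediate
6 | 1-[2-hydroxy-3,4,6-trimethoxy-5-(methoxymethoxy)phenyl]ethanone | CC(=O)c1c(OC)c(OCOC)c(OC)c(OC)c1O | intermediate
7 | 3-methoxyphenol | COc1cccc(O)c1 | starting material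
8 | 1-methoxy-3-(methoxymethoxy)benzene | COCOc1cccc(OC)c1 | intermediate
9 | [2-methoxy-6-(methoxymethoxy)phenyl]lithium | [Li]c1c(OC)cccc1OCOC | intermediate
10 | 2-iodo-1-methoxy-3-(methoxymethoxy)benzene | COCOc1cccc(OC)c1I | intermediate
11 | carbon monoxide | [C-]#[O+] | starting material
12 | 2-acetyl-3,5,6-trimethoxy-4-(methoxymethoxy)phenyl 2-methoxy-6-(methoxymethoxy)benzoate | CC(=O)c1c(OC)c(OCOC)c(OC)c(OC)c1OC(=O)c1c(OC)cccc1OCOC | intermediate
13 | 1-[2-hydroxy-3,4,6-trimethoxy-5-(methoxymethoxy)phenyl]-3-[2-methoxy-6-(methoxymethoxy)phenyl]propane-1,3-dione | COCOc1cccc(OC)c1C(=O)CC(=O)c1c(OC)c(OCOC)c(OC)c(OC)c1O | intermediate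
14 | 5,7,8-trimethoxy-6-(methoxymethoxy)-2-[2-methoxy-6-(methoxymethoxy)phenyl]-4H-chromen-4-one | COCOc1cccc(OC)c1-c1cc(=O)c2c(OC)c(OCOC)c(OC)c(OC)c2o1 | intermediate
15 | 6-hydroxy-2-(2-hydroxy-6-methoxyphenyl)-5,7,8-trimethoxy-4H-chromen-4-one | COc1cccc(O)c1-c1cc(=O)c2c(OC)c(O)c(OC)c(OC)c2o1 | target

**Step count**
Total steps: 7. Longest linear sequence: 5 (steps 1, 2, 3, 6, 7).

**Steps most likely to fail**

Step 6.
- Risk: oxidative addition and acyl transfer at the doubly ortho-substituted ring B may be slow. Hydrodeiodination of 10 or deactivation of the catalyst under CO could then take over. The sequence may also stall at the ester or diketone stage, because the acyl shift onto the hindered carbonyl is sluggish.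
- Fallback: ring C is built first and C2–C1' is then made by a Negishi coupling. The fallback sets out from 6, which is condensed with N,N-dimethylformamide dimethyl acetal (toluene, 90 °C) to (E)-3-(dimethylamino)-1-[2-hydroxy-3,4,6-trimethoxy-5-(methoxymethoxy)phenyl]prop-2-en-1-one F1. Brief warming with acetic acid in toluene, mild enough for the aryl MOM acetal, closes the ring with loss of dimethylamine to 5,7,8-trimethoxy-6-(methoxymethoxy)-4H-chromen-4-one F2. A hindered TMP–zinc amide base is then used. For chromones its C2/C3 site selectivity is known to be set by the choice of base and Lewis-acid additive. Zincation of C2–H gives [5,7,8-trimethoxy-6-(methoxymethoxy)-4-oxo-4H-chromen-2-yl]zinc chloride F3. Pd/SPhos-catalysed coupling of F3 with 10 comes back to the route at 14.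

Step 2.
- Risk: persulfate may be consumed by radical side paths, and the very electron-rich phenolate may be degraded oxidatively, so that conversion stays low.
- Fallback: oxidation goes up to the quinone level and then down again. The fallback sets out from 3, which undergoes a Teuber oxidation with Fremy's salt (aq KH2PO4/acetone) at its free para position to 2-acetyl-3,5,6-trimethoxy-1,4-benzoquinone F4. Reduction with aqueous sodium dithionite comes back to the route at 5.

Step 3.
- Risk: the 5-OH is flanked by two methoxy groups. Its alkylation may become slow enough for the chelated 2-OH to compete, with loss of site selectivity, and the hydroquinone may be air-oxidised under base.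
- Fallback: both hydroxyls are protected and one is then released selectively. The fallback sets out from 5, which is alkylated exhaustively (NaH, excess MOMCl, DMF) to 1-[3,4,6-trimethoxy-2,5-bis(methoxymethoxy)phenyl]ethanone F5. Catalytic iodine in methanol at rt should then remove only the acetal ortho to the acetyl group, whose cleavage is assisted by the neighbouring carbonyl oxygen and by the hydrogen bond in the product. This comes back to the route at 6.

**Further compounds**
F1 | step 6 | (E)-3-(dimethylamino)-1-[2-hydroxy-3,4,6-trimethoxy-5-(methoxymethoxy)phenyl]prop-2-en-1-one | CN(C)/C=C/C(=O)c1c(OC)c(OCOC)c(OC)c(OC)c1O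
F2 | step 6 | 5,7,8-trimethoxy-6-(methoxymethoxy)-4H-chromen-4-one | O=c1ccoc2c(OC)c(OC)c(OCOC)c(OC)c12
F3 | step 6 | [5,7,8-trimethoxy-6-(methoxymethoxy)-4-oxo-4H-chromen-2-yl]zinc chloride | Cl[Zn]c1cc(=O)c2c(OC)c(OCOC)c(OC)c(OC)c2o1
F4 | step 2 | 2-acetyl-3,5,6-trimethoxy-1,4-benzoquinone | CC(=O)C1=C(OC)C(=O)C(OC)=C(OC)C1=O
F5 | step 3 | 1-[3,4,6-trimethoxy-2,5-bis(methoxymethoxy)phenyl]ethanone | CC(=O)c1c(OC)c(OCOC)c(OC)c(OC)c1OCOC
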